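**Strategy.** Everything rests on cutting the pyranone, ring C, at C3–C4 and O1–C8a (flavone numbering; C9 is the CH2 on C3 and C10 the O–CH of oxepine ring D). Both bonds tie ring A to the C2=C3 edge shared by rings C and D, so a benzoxepin-5-one that already holds ring B, ring D and the C10 stereocentre serves as the nucleophile, and a symmetric 2,4,6-trifluorobenzoyl unit brings C4 and ring A. In one operation the ketone α-carbon is acylated and the new enolate oxygen displaces an ortho fluoride, closing ring C; the fluorines left at C5 and C7 later become the two ring A oxygens. The precursor is a (2R)-2-(2-silyloxypropan-2-yl)-8-(methoxymethoxy)-1-benzoxepin-5-one.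

Key step: step 8

Remark: the L-fructose-derived enantiomer of the Shi ketone is assumed to be purchasable (otherwise made from L-sorbose); "oxepinoflavone" below means a flavone whose C3 and C2' are joined by the bridge C9H2–C10H–O (ring D), named with flavone numbering.

**Step 1**
Reactants: 1 2-methylbut-3-en-2-ol; 2 triethyl orthoacetate
Product: 5 ethyl 5-methylhex-4-enoate, via mixed orthoester 3 (not isolated), via ketene acetal 4 (not isolated)
Conditions: EtCO2H (cat.), excess 2, 140 °C, EtOH distilled off
Reagents that add atoms: none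
Why: Johnson–Claisen rearrangement, in which acid-catalysed exchange and loss of ethanol give the allyl ketene acetal whose chair [3,3] shift across the tertiary allylic C–O bond should deliver the γ,δ-unsaturated ester with the trisubstituted alkene and no stereocentre.

**Step 2**
Reactants: 5 ethyl 5-methylhex-4-enoate
Product: 6 N-methoxy-N,5-dimethylhex-4-enamide
Conditions: MeNH(OMe)·HCl, i-PrMgCl, THF, −20 → 0 °C
Reagents that add atoms: N,O-dimethylhydroxylamine hydrochloride, CNOC.Cl
Why: Ester aminolysis by the chloromagnesium amide (Weinreb amide formation) should stop cleanly at the amide, which is chosen because it cannot lactonise onto the tertiary alcohol made in step 5 and cannot over-add in step 7.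

**Step 3**
Reactants: 6 N-methoxy-N,5-dimethylhex-4-enamide
Product: 7 3-[(2S)-3,3-dimethyloxiran-2-yl]-N-methoxy-N-methylpropanamide
Conditions: L-fructose-derived Shi ketone (1,2:4,5-di-O-isopropylidene-β-L-erythro-2,3-hexodiulo-2,6-pyranose, 0.3 equiv), KHSO5 (as the triple salt 2KHSO5·KHSO4·K2SO4), K2CO3, Bu4NHSO4 (cat.), MeCN–CH2(OMe)2–aq Na2B4O7 buffer, 0 °C
Reagents that add atoms: potassium peroxymonosulfate, [K+].[O-]S(=O)(=O)OO
Why: Shi asymmetric epoxidation, in which the chiral dioxirane meets the trisubstituted alkene in a spiro transition state and the L-fructose-derived ketone, being the mirror image of the usual catalyst (which gives the R epoxide with 2-methylalk-2-enes), should set the epoxide CH carbon as S.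

**Step 4**
Reactants: 8 4-bromoresorcinol
Product: 9 2-bromo-5-(methoxymethoxy)phenol
Conditions: MOMCl (1.0 equiv), i-Pr2NEt, CH2Cl2, −20 → 0 °C
Reagents that add atoms: chloromethyl methyl ether, COCCl
Why: Mono-O-alkylation (MOM ether formation) should go mainly to the hydroxyl para to bromine, which is less hindered and more nucleophilic than the one flanked by bromine, with the regioisomer and the bis-ether removed by chromatography.

**Step 5**
Reactants: 7 3-[(2S)-3,3-dimethyloxiran-2-yl]-N-methoxy-N-methylpropanamide; 9 2-bromo-5-(methoxymethoxy)phenol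
Product: 10 (4R)-4-[2-bromo-5-(methoxymethoxy)phenoxy]-5-hydroxy-N-methoxy-N,5-dimethylhexanamide
Conditions: Cs2CO3 (0.3 equiv), DMF, 90 °C
Reagents that add atoms: none
Why: Base-mediated SN2 opening of the epoxide by the phenoxide can only occur at the secondary carbon (the tertiary one is closed to SN2 and no acid is present), so inversion should turn the S epoxide carbon into the R aryl ether centre C10 and leave the tertiary alcohol.

**Step 6**
Reactants: 10 (4R)-4-[2-bromo-5-(methoxymethoxy)phenoxy]-5-hydroxy-N-methoxy-N,5-dimethylhexanamide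
Product: 11 (4R)-4-[2-bromo-5-(methoxymethoxy)phenoxy]-N-methoxy-N,5-dimethyl-5-(triethylsilyloxy)hexanamide
Conditions: TESOTf (1.1 equiv), 2,6-lutidine, CH2Cl2, −78 °C, cold quench
Reagents that add atoms: triethylsilyl trifluoromethanesulfonate, CC[Si](CC)(CC)OS(=O)(=O)C(F)(F)F
Why: Silyl triflate silylation of the hindered tertiary alcohol is fast at −78 °C, removes the only acidic proton before the organolithium and enolate steps, and with little excess reagent should leave the aryl MOM ether untouched.

**Step 7**
Reactants: 11 (4R)-4-[2-bromo-5-(methoxymethoxy)phenoxy]-N-methoxy-N,5-dimethyl-5-(triethylsilyloxy)hexanamide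
Product: 14 (2R)-8-(methoxymethoxy)-2-[2-(triethylsilyloxy)propan-2-yl]-3,4-dihydro-2H-1-benzoxepin-5-one, via aryllithium 12 (not isolated), via tetrahedral lithium adduct 13 (not isolated)
Conditions: t-BuLi (2.1 equiv), THF, −78 °C; AcOH
Reagents that add atoms: none
Why: Parham cyclisation, in which bromine–lithium exchange outruns attack on the amide, the aryllithium adds 7-exo-trig to the Weinreb amide and the chelated adduct releases the ketone only on protonation, so over-addition should not occur and the remote stereocentre is untouched.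

**Step 8**
Reactants: 14 (2R)-8-(methoxymethoxy)-2-[2-(triethylsilyloxy)propan-2-yl]-3,4-dihydro-2H-1-benzoxepin-5-one; 15 2,4,6-trifluorobenzoyl chloride
Product: 17 (10R)-5,7-difluoro-4'-(methoxymethoxy)-10-[2-(triethylsilyloxy)propan-2-yl]oxepinoflavone, via diketone 16 (not isolated)
Conditions: LiN(SiMe3)2 (2.2 equiv), THF, −78 °C; 15 (1.05 equiv), −78 → −20 °C; AcOH; then crude 16, K2CO3, DMF, rt → 50 °C
Reagents that add atoms: none
Why: LiN(SiMe3)2 forms the lithium enolate at the only enolisable carbon of 14 (oxepinone C4, the future flavone C3), which attacks the acid chloride in a Claisen-type C-acylation to form C3–C4, and the second equivalent of base deprotonates diketone 16 as it forms, shielding it from a second acylation. With K2CO3 the enolate oxygen on the ring B side (the future O1) adds to an ortho C–F carbon of the trifluorophenyl ring and fluoride leaves from the Meisenheimer adduct, an intramolecular SNAr that forms O1–C8a. The closest known reaction type is the chromone and flavone synthesis from ketone enolates and 2-fluorobenzoyl chlorides by acylation then SNAr. Ring C closes in a 6-endo-trig addition–elimination, the oxygen adding to C8a as the β-carbon of the C8a=C4a–C4=O acceptor that lies inside the new ring; no stereocentre is formed, and C10 is safe because its C–O bond is γ to the carbonyl and cannot undergo E1cB loss. The step needs C- over O-acylation, which the lithium counter-ion in THF and the excess base that traps the diketone as its chelated enolate should secure. It also needs a single site of closure, which is fixed because both ortho carbons of the aroyl ring carry fluorine and are equivalent by symmetry while no other oxygen can reach them in a six-membered ring.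

**Step 9**
Reactants: 17 (10R)-5,7-difluoro-4'-(methoxymethoxy)-10-[2-(triethylsilyloxy)propan-2-yl]oxepinoflavone; 18 2-methylbut-3-yn-2-ol
Product: 19 (10R)-5-fluoro-4'-(methoxymethoxy)-7-[(2-methylbut-3-yn-2-yl)oxy]-10-[2-(triethylsilyloxy)propan-2-yl]oxepinoflavone
Conditions: 18 (3 equiv), NaH (2.5 equiv), THF, 0 °C; then 17, DMF, 0 °C → rt
Reagents that add atoms: none
Why: Nucleophilic aromatic substitution (addition–elimination) should take place at C7, which is para to the C4 carbonyl and flanked only by hydrogens, in preference to C5, which is peri to the carbonyl and shielded from a bulky tertiary alkoxide in a cation-solvating medium.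

**Step 10**
Reactants: 19 (10R)-5-fluoro-4'-(methoxymethoxy)-7-[(2-methylbut-3-yn-2-yl)oxy]-10-[2-(triethylsilyloxy)propan-2-yl]oxepinoflavone
Product: 23 (10R)-5-fluoro-4'-(methoxymethoxy)-10-[2-(triethylsilyloxy)propan-2-yl]-7,8-(2,2-dimethylpyrano)oxepinoflavone, via allenyl dienone 20 (not isolated), via allenyl phenol 21 (not isolated), via quinone methide 22 (not isolated)
Conditions: PhNEt2, 160 °C
Reagents that add atoms: none
Why: Aryl propargyl ether Claisen rearrangement, enolisation, 1,5-hydrogen shift and 6π-oxa-electrocyclisation should build the 2,2-dimethylchromene at C8, because in a chromone without a free 5-hydroxyl the C7–C8 bond has the higher double-bond character (as with 7-propargyloxycoumarins), which is the reason C5 still carries fluorine here.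

**Step 11**
Reactants: 23 (10R)-5-fluoro-4'-(methoxymethoxy)-10-[2-(triethylsilyloxy)propan-2-yl]-7,8-(2,2-dimethylpyrano)oxepinoflavone
Product: 25 (10R)-5-hydroxy-4'-(methoxymethoxy)-10-[2-(triethylsilyloxy)propan-2-yl]-7,8-(2,2-dimethylpyrano)oxepinoflavone, via sulfonylethyl ether 24 (not isolated)
Conditions: MeSO2CH2CH2OH (2 equiv), NaH (4 equiv), DMF, 0 °C → rt; AcOH
Reagents that add atoms: 2-(methylsulfonyl)ethanol, CS(=O)(=O)CCO
Why: SNAr at C5 (ortho to the C4 carbonyl) by the primary alkoxide followed by E1cB loss of methyl vinyl sulfone should leave the chelated 5-phenoxide, the alkoxide acting as a hydroxide surrogate that spares the pyranone ring.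

**Step 12**
Reactants: 25 (10R)-5-hydroxy-4'-(methoxymethoxy)-10-[2-(triethylsilyloxy)propan-2-yl]-7,8-(2,2-dimethylpyrano)oxepinoflavone
Product: 26 (10R)-5,4'-dihydroxy-10-(2-hydroxypropan-2-yl)-7,8-(2,2-dimethylpyrano)oxepinoflavone (CNP0329736.1)
Conditions: HCl (1.25 M in MeOH), THF, rt → 40 °C
Reagents that add atoms: none
Why: Acid-catalysed methanolysis (acetal exchange of the MOM ether, protodesilylation of the tertiary silyl ether) should remove both groups in one operation under conditions that the chromene and the inductively deactivated tertiary alcohol tolerate, with C10 not involved.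

**Compound list**
1 | 2-methylbut-3-en-2-ol | CC(C)(O)C=C | starting material
2 | triethyl orthoacetate | CCOC(C)(OCC)OCC | starting material
3 | 1,1-diethoxy-1-[(2-methylbut-3-en-2-yl)oxy]ethane (mixed orthoester, not isolated) | CCOC(C)(OCC)OC(C)(C)C=C | intermediate
4 | 1-ethoxy-1-[(2-methylbut-3-en-2-yl)oxy]ethene (ketene acetal, not isolated) | C=C(OCC)OC(C)(C)C=C | intermediate
5 | ethyl 5-methylhex-4-enoate | CCOC(=O)CCC=C(C)C | intermediate
6 | N-methoxy-N,5-dimethylhex-4-enamide | CON(C)C(=O)CCC=C(C)C | intermediate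
7 | 3-[(2S)-3,3-dimethyloxiran-2-yl]-N-methoxy-N-methylpropanamide | CON(C)C(=O)CC[C@@H]1OC1(C)C | intermediate
8 | 4-bromoresorcinol (4-bromobenzene-1,3-diol) | Oc1ccc(Br)c(O)c1 | starting material
9 | 2-bromo-5-(methoxymethoxy)phenol | COCOc1ccc(Br)c(O)c1 | intermediate
10 | (4R)-4-[2-bromo-5-(methoxymethoxy)phenoxy]-5-hydroxy-N-methoxy-N,5-dimethylhexanamide | CON(C)C(=O)CC[C@@H](Oc1cc(OCOC)ccc1Br)C(C)(C)O | intermediate
11 | (4R)-4-[2-bromo-5-(methoxymethoxy)phenoxy]-N-methoxy-N,5-dimethyl-5-(triethylsilyloxy)hexanamide | CON(C)C(=O)CC[C@@H](Oc1cc(OCOC)ccc1Br)C(C)(C)O[Si](CC)(CC)CC | intermediate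
12 | aryllithium from 11, lithium in place of bromine (not isolated) | CON(C)C(=O)CC[C@@H](Oc1cc(OCOC)ccc1[Li])C(C)(C)O[Si](CC)(CC)CC | intermediate
13 | lithium (2R)-5-[methoxy(methyl)amino]-8-(methoxymethoxy)-2-[2-(triethylsilyloxy)propan-2-yl]-2,3,4,5-tetrahydro-1-benzoxepin-5-olate (C5 undefined, not isolated) | CON(C)C1(O[Li])CC[C@H](C(C)(C)O[Si](CC)(CC)CC)Oc2cc(OCOC)ccc12 | intermediate
14 | (2R)-8-(methoxymethoxy)-2-[2-(triethylsilyloxy)propan-2-yl]-3,4-dihydro-2H-1-benzoxepin-5-one | O=C1CC[C@H](C(C)(C)O[Si](CC)(CC)CC)Oc2cc(OCOC)ccc12 | intermediate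
15 | 2,4,6-trifluorobenzoyl chloride | O=C(Cl)c1c(F)cc(F)cc1F | starting material
16 | (2R)-8-(methoxymethoxy)-4-(2,4,6-trifluorobenzoyl)-2-[2-(triethylsilyloxy)propan-2-yl]-3,4-dihydro-2H-1-benzoxepin-5-one (C4 epimers and enol forms, not isolated) | O=C(c1c(F)cc(F)cc1F)C1C[C@H](C(C)(C)O[Si](CC)(CC)CC)Oc2cc(OCOC)ccc2C1=O | intermediate
17 | (10R)-5,7-difluoro-4'-(methoxymethoxy)-10-[2-(triethylsilyloxy)propan-2-yl]oxepinoflavone | Fc1cc(F)c2c(=O)c3c(oc2c1)-c1ccc(OCOC)cc1O[C@@H](C(C)(C)O[Si](CC)(CC)CC)C3 | intermediate
18 | 2-methylbut-3-yn-2-ol | CC(C)(O)C#C | starting material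
19 | (10R)-5-fluoro-4'-(methoxymethoxy)-7-[(2-methylbut-3-yn-2-yl)oxy]-10-[2-(triethylsilyloxy)propan-2-yl]oxepinoflavone | C#CC(C)(C)Oc1cc(F)c2c(=O)c3c(oc2c1)-c1ccc(OCOC)cc1O[C@@H](C(C)(C)O[Si](CC)(CC)CC)C3 | intermediate
20 | 7-oxo-7,8-dihydro dienone carrying 8-(3-methylbuta-1,2-dienyl), the first Claisen product (C8 undefined, not isolated) | CC(C)=C=CC1C(=O)C=C(F)C2=C1OC1=C(C2=O)C[C@H](C(C)(C)O[Si](CC)(CC)CC)Oc2cc(OCOC)ccc21 | intermediate
21 | (10R)-5-fluoro-7-hydroxy-8-(3-methylbuta-1,2-dienyl)-4'-(methoxymethoxy)-10-[2-(triethylsilyloxy)propan-2-yl]oxepinoflavone (not isolated) | CC(C)=C=Cc1c(O)cc(F)c2c(=O)c3c(oc12)-c1ccc(OCOC)cc1O[C@@H](C(C)(C)O[Si](CC)(CC)CC)C3 | intermediate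
22 | ortho-quinone methide with 7-oxo and 8-(3-methylbut-2-enylidene) groups (alkene geometry undefined, not isolated) | CC(C)=CC=C1C(=O)C=C(F)C2=C1OC1=C(C2=O)C[C@H](C(C)(C)O[Si](CC)(CC)CC)Oc2cc(OCOC)ccc21 | intermediate
23 | (10R)-5-fluoro-4'-(methoxymethoxy)-10-[2-(triethylsilyloxy)propan-2-yl]-7,8-(2,2-dimethylpyrano)oxepinoflavone (pyran oxygen on C7, CH=CH on C8) | CC1(C)C=Cc2c(cc(F)c3c(=O)c4c(oc23)-c2ccc(OCOC)cc2O[C@@H](C(C)(C)O[Si](CC)(CC)CC)C4)O1 | intermediate
24 | 5-[2-(methylsulfonyl)ethoxy] analogue of 23 (not isolated) | CC1(C)C=Cc2c(cc(OCCS(C)(=O)=O)c3c(=O)c4c(oc23)-c2ccc(OCOC)cc2O[C@@H](C(C)(C)O[Si](CC)(CC)CC)C4)O1 | intermediate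
25 | (10R)-5-hydroxy-4'-(methoxymethoxy)-10-[2-(triethylsilyloxy)propan-2-yl]-7,8-(2,2-dimethylpyrano)oxepinoflavone | CC1(C)C=Cc2c(cc(O)c3c(=O)c4c(oc23)-c2ccc(OCOC)cc2O[C@@H](C(C)(C)O[Si](CC)(CC)CC)C4)O1 | intermediate
26 | (10R)-5,4'-dihydroxy-10-(2-hydroxypropan-2-yl)-7,8-(2,2-dimethylpyrano)oxepinoflavone, CNP0329736.1 | CC1(C)C=Cc2c(cc(O)c3c(=O)c4c(oc23)-c2ccc(O)cc2O[C@@H](C(C)(C)O)C4)O1 | target

**Totals.** Total step count: 12. Longest linear sequence: 11 steps (steps 1, 2, 3, 5, 6, 7, 8, 9, 10, 11, 12); step 4 is a one-step branch.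

**Steps most likely to fail**

Step 8 (key step). Acylation may occur on the enolate oxygen instead of on carbon, or the amide base may attack the activated fluoroarene before the diketone forms. Fallback: from 14, the lithium enolate (LiN(SiMe3)2, THF, −78 °C) is added to 2,4,6-trifluorobenzaldehyde in an aldol addition, which can only form the C–C bond, and AcOH quench should give the β-hydroxy ketone F1 as a diastereomer mixture. Dess–Martin periodinane in CH2Cl2 oxidises it to diketone 16, now isolated, and K2CO3 in DMF closes ring C as in the main route, which is rejoined at 17.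

Step 5. Ring opening at the neopentyl-like epoxide carbon may be too slow with the hindered, weakly nucleophilic ortho-bromophenoxide, so that epoxide and amide decompose at the temperature needed. Fallback: the C–O bond is formed intramolecularly after the aryl–carbonyl bond. From 9, n-BuLi (1 equiv) then t-BuLi (2 equiv) in THF at −78 °C should give lithium 2-lithio-5-(methoxymethoxy)phenolate F2. It acylates on Weinreb amide 7, whose epoxide is inert to aryllithiums at this temperature, and AcOH quench gives the ortho-hydroxyaryl ketone F3. K2CO3 in DMF at 60 °C, which ionises only the phenol, lets the phenoxide open the epoxide at its secondary carbon in a 7-exo-tet closure with inversion to give hydroxy oxepinone F4. TESOTf/2,6-lutidine at −78 °C converts this into 14, where the route is rejoined with steps 6 and 7 bypassed.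

Step 9. Attack of the bulky tertiary alkoxide may be slow and poorly selective between C7 and the sodium-chelated C5 position, with loss of the silyl group on prolonged exposure. Fallback: from 17, one equivalent of the small primary alkoxide of 2-(methylsulfonyl)ethanol (NaH, DMF, 0 °C) displaces the 7-fluoride to give the sulfonylethyl ether F5, which loses methyl vinyl sulfone in the flask and after AcOH quench leaves the 7-hydroxy-5-fluoro compound F6. Copper-catalysed O-propargylation of this phenol with 3-chloro-3-methylbut-1-yne (CuCl2 cat., DBU, MeCN, 0 °C) then gives propargyl ether 19, where the route is rejoined.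

**Further compounds**
F1 | step 8 | (2R)-4-[hydroxy(2,4,6-trifluorophenyl)methyl]-8-(methoxymethoxy)-2-[2-(triethylsilyloxy)propan-2-yl]-3,4-dihydro-2H-1-benzoxepin-5-one (new centres undefined) | OC(c1c(F)cc(F)cc1F)C1C[C@H](C(C)(C)O[Si](CC)(CC)CC)Oc2cc(OCOC)ccc2C1=O
F2 | step 5 | lithium 2-lithio-5-(methoxymethoxy)phenolate | [Li]Oc1cc(OCOC)ccc1[Li]
F3 | step 5 | 3-[(2S)-3,3-dimethyloxiran-2-yl]-1-[2-hydroxy-4-(methoxymethoxy)phenyl]propan-1-one | O=C(CC[C@@H]1OC1(C)C)c1ccc(OCOC)cc1O
F4 | step 5 | (2R)-2-(2-hydroxypropan-2-yl)-8-(methoxymethoxy)-3,4-dihydro-2H-1-benzoxepin-5-one | O=C1CC[C@H](C(C)(C)O)Oc2cc(OCOC)ccc12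
F5 | step 9 | (10R)-5-fluoro-4'-(methoxymethoxy)-7-[2-(methylsulfonyl)ethoxy]-10-[2-(triethylsilyloxy)propan-2-yl]oxepinoflavone | CS(=O)(=O)CCOc1cc(F)c2c(=O)c3c(oc2c1)-c1ccc(OCOC)cc1O[C@@H](C(C)(C)O[Si](CC)(CC)CC)C3
F6 | step 9 | (10R)-5-fluoro-7-hydroxy-4'-(methoxymethoxy)-10-[2-(triethylsilyloxy)propan-2-yl]oxepinoflavone | Oc1cc(F)c2c(=O)c3c(oc2c1)-c1ccc(OCOC)cc1O[C@@H](C(C)(C)O[Si](CC)(CC)CC)C3
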